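Remark on the chemistry: isoflavone numbering is used from compound 13 onwards (ring A: C5–C8, ring B: primed positions), and species that exist in the flask as metal phenoxides or alkoxides are written in their neutral form.

## Analysis of the target

Kanzonol T (20) is an isoflavone. A γ-pyrone (ring C) carries ring B at C3 and is fused to a phloroglucinol-type ring A with hydroxyls at C5 and C7 and a 3-hydroxy-3-methylbutyl chain at C6. Ring B has a free 2'-hydroxyl and a 2,2-dimethyl-2H-pyran fused across C3'–C4', with the pyran oxygen on C4'. There is no stereocentre, and the only alkene with a geometry is the cis double bond locked inside the pyran. The sensitive groups are the chromene (acid, oxidants, hydrogenation), the tertiary alcohol flanked by two phenols (it can cyclise to a chroman under strong acid), the pyrone (hard nucleophiles, strong base) and the three phenols. The difficulty is regiochemical: the chain must sit on C6 and not C8, and the pyran must close onto the 4'-oxygen and not the 2'-oxygen. The strategy rests on one feature: C3''' of the chain and C2'' of the pyran are both oxygen-bearing C(CH3)2 carbons, and each lies in a six-membered relationship to a phenolic oxygen (5-O via C6–C1'''–C2''', and 4'-O via C3'–C4''=C3''). Both can therefore be carried as carbonyl carbons of six-membered aryl lactones, a dihydrocoumarin on ring A and a coumarin on ring B, and the four methyl groups can be added at the end.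

## Retrosynthetic reasoning

**20 ⇐ 19 ⇐ 18.** The last protecting group is removed (19 → 20). Before that only the O4'–C2'' bond is cut, which opens the pyran to the Z-allylic tertiary alcohol 18. This cut is chosen because the forward reaction is a mild cyclodehydration that forms no carbon–carbon bond. It requires that the 2'-oxygen is masked (MOM ether), so that the 4'-hydroxyl is the only phenol that can close.

**18 ⇐ 17 (made in the flask from 16).** All four C–CH3 bonds at C3''' and C2'' are cut, and each carbinol carbon becomes a lactone carbonyl tied to 5-O and to 4'-O. This gives bis-lactone 17. The methyl groups are the simplest carbons to add late, and the two lactone oxygens record the regiochemistry (chain at C6, pyran oxygen at C4'). The forward reaction needs a methyl-metal reagent to add twice to each lactone while the pyrone is left alone; the free 7-hydroxyl, as its phenoxide, provides that protection. Compound 17 is reached from its 7-O-acetate 16, which is needed for a practical reason given in the next paragraph.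

**16 ⇐ 14 ⇐ 13.** The MOM group must go onto the 2'-oxygen in the presence of the 7-hydroxyl. In diol 14 the 7-OH is the more acidic and less hindered phenol, so it is capped first with one equivalent of an acylating agent; the MOM group is then placed on the remaining 2'-OH. The acetate is cleaved by the methyl reagent itself at the start of the key step. Diol 14 comes from methyl ether 13. A robust ether is required on the 2'-oxygen during the Lewis-acid steps that build ring C: an acetal would not survive, and a free 2'-hydroxyl next to the deoxybenzoin ketone would dehydrate to a 2-arylbenzofuran.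

**13 ⇐ 12 ⇐ 3 + 11.** Ring C is cut at O1–C2 and C2–C3 (insertion of one formyl carbon into deoxybenzoin 12), and then at C4–C4a (Friedel–Crafts acylation of dihydrocoumarin 3 by arylacetic acid 11). Acylating the preformed lactone 3 is the point of the plan for ring A. The acylated carbon is flanked by the lactone oxygen and one free hydroxyl, so ring C can only close onto that hydroxyl. This places the chain at C6 and the lactone on 5-O.

**3 ⇐ 1 + 2.** The dihydrocoumarin is cut at the aryl–CH2 bond and the lactone C–O bond. Because 1 is threefold symmetric, the annulation with 2 has no regiochemical choice.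

**11 ⇐ 9 ⇐ 8 ⇐ 7 ⇐ 6 ⇐ 4.** The acetic acid unit on C1' comes from oxidative cleavage of a C-allyl group (9, via aldehyde 10). The C-allyl group comes from Claisen rearrangement of allyl ether 7, which has only one free ortho position, so 8 forms with the new carbon on the future C1'. Coumarin 6 is cut at its C3=C4 bond and lactone C–O bond back to the symmetric aldehyde 4, via cinnamate 5.

## Alternatives that were turned down

**Alternative 1:** The C3–C1' bond is cut inside a temporary six-membered lactone that links the 2'-oxygen to a carboxyl group on C2 of the pyrone. In the forward step a zerovalent palladium catalyst, generated from Pd(OAc)2 and a phosphine with a carbonate base, would insert into the C3–Br bond of aryl ester A1 and arylate the only ortho C–H of the chromenyl ester, giving bridged isoflavone A2.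
- For it: the plan is convergent; the tether leaves no positional choice on ring B, since the other ortho carbon is the pyran fusion atom; the chromene and the hydroxylated chain are complete before the union.
- Against it: the carboxyl carbon is not part of the target. It must be removed from A2 by lactone hydrolysis and decarboxylation, and decarboxylation at C2 of a pyrone needs strong heating, which is hard to reconcile with a 2,2-dimethylchromene and a tertiary alcohol. The ring A half of A1 must still be made with the chain on C6 and not C8, which the tether does not address. The chromene alkene could also engage the palladium intermediate in a Heck-type side reaction.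
- Comparison: this plan is stronger than the chosen one on the security of the aryl–pyrone bond and on convergence; the chosen route makes that bond by an acylation with a regiochemical bias, not a constraint. In exchange, the chosen route keeps every tether carbon in the product, uses the same tethers to decide C6 versus C8 and 4'-O versus 2'-O, and exposes the chromene and carbinols only in the last three steps.

**Alternative 2:** Ring B is cut at C1'–C6' and C2'–C3' into a four-carbon diene, the bicyclic 2-pyranone A3 that already contains the dimethylpyran, and a two-carbon alkyne, the ynol ether A4 on C3 of a finished ring A/C pyrone. Heating would join them in a [4+2] cycloaddition followed by cycloreversion with loss of CO2, giving A5.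
- For it: ring B is formed with all its substituents in one operation; the pyran never has to be closed regioselectively; the polarisation of the partners (nucleophilic alkyne carbon remote from oxygen, electrophilic C6 of the pyranone) points to the required orientation.
- Against it: such pyranone cycloadditions need prolonged heating, and an alkoxyalkyne with β-hydrogens in its alkyl group fragments by a retro-ene path in the same temperature range. The 4-alkoxy group makes the diene less electron-poor, so the inverse-demand pairing is weak. The 2H-pyran of A3 can open by a retro-6π reaction. A4 needs a long sequence, its ring A part still has the C6/C8 problem, and three kinds of protecting group must be removed at the end.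
- Comparison: step economy is poorer and the thermal window is narrow. The plan is stronger on one point, the unambiguous placing of the pyran on ring B; the chosen route secures this through the coumarin oxygen and a 2'-O protecting group.

**Alternative 3:** Ring C is cut at O1–C8a and C4–C4a. Fluoride (CsF) would convert silyl triflate A6 into aryne A7. The enol oxygen of formylacetate A8, which carries ring B with its chromene, is meant to add at C8a, remote from the MOM-oxy substituent, and the aryl anion at C4a would then attack the ester to close the pyrone, giving A9.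
- For it: A6 has a ring A pattern that is symmetric about the chain, so the C6/C8 question does not arise. This is a cleaner answer than the acylation bias of the chosen route. The conditions are mild and the union is convergent.
- Against it: a formylacetate enolate is ambident, and arynes are normally attacked by its carbon, which leads to C-arylation or acyl-alkylation and not O-arylation. The aryl anion is flanked by two ortho substituents. The tetrasubstituted A6 takes many steps, fluoride must spare the triethylsilyl ether, and three MOM groups plus the silyl ether must be removed in acid in the presence of the chromene.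
- Comparison: this plan is more elegant on ring A regiocontrol and convergence, but its decisive bond formation depends on an uncommon O-selective aryne capture. In the chosen route the decisive step is exhaustive methylation of lactones, a long-established reaction type, and fewer protecting groups are needed (one methyl ether, one sacrificial acetate, one MOM ether).

Key step: step 11

## Route

Step 1
Reactants: 1 phloroglucinol; 2 acrylic acid
Product: 3 5,7-dihydroxychroman-2-one (5,7-dihydroxy-3,4-dihydrocoumarin)
Conditions: polystyrenesulfonic acid resin (H+ form), toluene, reflux, water separator; 1.0 equiv of 2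
Reagents that add atoms: none
Why: Acid-catalysed Friedel–Crafts conjugate alkylation (hydroarylation) of the triphenol by acrylic acid followed by lactonisation onto an ortho hydroxyl; the three ring positions of 1 are equivalent, so only one dihydrocoumarin can form, and one equivalent of 2 limits a second annulation.

Step 2
Reactants: 4 2,6-dihydroxybenzaldehyde
Product: 6 5-hydroxycoumarin, via ethyl (E)-3-(2,6-dihydroxyphenyl)acrylate 5 (not isolated)
Conditions: Ph3P=CHCO2Et, PhNEt2, reflux
Reagents that add atoms: ethyl (triphenylphosphoranylidene)acetate, CCOC(=O)C=P(c1ccccc1)(c1ccccc1)c1ccccc1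
Why: Wittig olefination with the stabilised ylide gives cinnamate 5; in refluxing diethylaniline the alkene isomerises and the Z form lactonises with loss of ethanol, and either hydroxyl of the symmetric aldehyde gives the same coumarin.

Step 3
Reactants: 6 5-hydroxycoumarin
Product: 7 5-(allyloxy)coumarin
Conditions: allyl bromide, K2CO3, acetone, reflux
Reagents that add atoms: allyl bromide, C=CCBr
Why: Williamson O-alkylation of the only phenol under carbonate conditions that leave the coumarin lactone closed.

Step 4
Reactants: 7 5-(allyloxy)coumarin
Product: 8 6-allyl-5-hydroxycoumarin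
Conditions: PhNEt2, 200 °C
Reagents that add atoms: none
Why: Aromatic Claisen rearrangement; of the two ortho positions only C6 carries hydrogen (the other is the ring-fusion carbon C4a), so the [3,3] shift and tautomerisation should place the allyl group on C6, the future C1' of ring B.

Step 5
Reactants: 8 6-allyl-5-hydroxycoumarin
Product: 9 6-allyl-5-methoxycoumarin
Conditions: MeI, K2CO3, DMF, rt
Reagents that add atoms: iodomethane, CI
Why: Williamson O-methylation; the methyl ether is chosen because it survives the BF3-mediated steps, where an acetal would be lost and a free hydroxyl would later attack the deoxybenzoin ketone to give a 2-arylbenzofuran.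

Step 6
Reactants: 9 6-allyl-5-methoxycoumarin
Product: 11 2-(5-methoxy-2-oxo-2H-chromen-6-yl)acetic acid, via arylacetaldehyde 10 (not isolated)
Conditions: OsO4 (cat.), NaIO4, 2,6-lutidine, dioxane–H2O, rt; then NaClO2, NaH2PO4, 2-methyl-2-butene, t-BuOH–H2O, rt
Reagents that add atoms: osmium tetroxide, O=[Os](=O)(=O)=O; sodium periodate, [Na+].[O-]I(=O)(=O)=O; sodium chlorite, [Na+].[O-]Cl=O
Why: Lemieux–Johnson cleavage of the electron-rich terminal alkene (the electron-poor, conjugated coumarin C3=C4 bond reacts far more slowly with OsO4), followed by Pinnick oxidation of the sensitive arylacetaldehyde without isolation.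

Step 7
Reactants: 3 5,7-dihydroxychroman-2-one; 11 2-(5-methoxy-2-oxo-2H-chromen-6-yl)acetic acid
Product: 12 5,7-dihydroxy-8-[2-(5-methoxy-2-oxo-2H-chromen-6-yl)acetyl]chroman-2-one
Conditions: BF3·OEt2 (neat), 80 °C; aq. NaOAc work-up
Reagents that add atoms: none
Why: Friedel–Crafts C-acylation of a phloroglucinol-type ring by a BF3-activated carboxylic acid (the standard deoxybenzoin synthesis); C8 is para to the 5-OH and flanked by only one BF3-complexed hydroxyl, whereas C6 lies between two, so C8 should be favoured as in acylations of 5,7-dihydroxycoumarins; the minor C6 isomer is to be removed at this stage.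

Step 8
Reactants: 12 deoxybenzoin from step 7
Product: 13 7-hydroxy-2'-methoxy bis-lactone isoflavone (dihydrocoumarin lactone across C6 and 5-O, coumarin lactone across C3' and 4'-O)
Conditions: BF3·OEt2, DMF, 50 °C; then MsCl, 70 °C
Reagents that add atoms: N,N-dimethylformamide, CN(C)C=O
Why: Formylative isoflavone ring closure: the iminium reagent from DMF and MsCl condenses at the activated methylene and the enaminone cyclises onto the only free ortho hydroxyl (the other ortho oxygen is held in the lactone), which fixes the chain at C6 and the lactone on 5-O.

Step 9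
Reactants: 13 7-hydroxy-2'-methoxy bis-lactone isoflavone
Product: 14 7,2'-dihydroxy bis-lactone isoflavone
Conditions: BBr3 (excess), CH2Cl2, −78 °C → rt
Reagents that add atoms: none
Why: Lewis-acid cleavage of the single aryl methyl ether; aryl lactones, the coumarin and the pyrone tolerate BBr3, and at the isoflavone stage the freed 2'-OH no longer has a ketone to condense with.

Step 10
Reactants: 14 7,2'-dihydroxy bis-lactone isoflavone
Product: 16 7-O-acetyl-2'-O-MOM bis-lactone isoflavone, via 7-O-acetyl-2'-hydroxy bis-lactone 15 (not isolated)
Conditions: Ac2O (1.0 equiv), Et3N, THF, −20 °C; then MOMCl, i-Pr2NEt, 0 °C → rt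
Reagents that add atoms: acetic anhydride, CC(=O)OC(C)=O; chloromethyl methyl ether, COCCl
Why: Site-selective O-acylation followed by O-alkylation: the 7-OH, para to the pyrone carbonyl, is the more acidic and less hindered phenol and takes the single equivalent of anhydride, after which only the hindered 2'-OH is left for MOMCl; the acetate is a sacrificial mask that the next step removes.

Step 11
Reactants: 16 7-O-acetyl-2'-O-MOM bis-lactone isoflavone
Product: 18 2'-O-MOM seco-Kanzonol T (Z-3-hydroxy-3-methylbut-1-enyl on C3', free 4'-OH, 3-hydroxy-3-methylbutyl on C6), via 7-hydroxy-2'-O-MOM bis-lactone 17 (not isolated)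
Conditions: MeLi (excess, ca. 12 equiv), CeCl3 (anhydrous, ca. 12 equiv), THF, −78 → 0 °C; sat. aq. NH4Cl, 0 °C
Reagents that add atoms: methyllithium, [Li]C
Why: The aryl acetate is the most electrophilic carbonyl and is cleaved first, its acetyl group leaving as tert-butoxide and unveiling the 7-phenoxide of 17. The organocerium reagent then adds to the ring A lactone carbonyl, the tetrahedral intermediate expels the 5-phenoxide, and the resulting methyl ketone, which CeCl3 keeps from enolising, takes a second methyl group to give the C3''' carbinol. At ring B, 1,2-addition to the coumarin carbonyl, ring opening to the Z-enone 4'-phenoxide and a second 1,2-addition give the Z-allylic tertiary alkoxide at C2''; the Z geometry is inherited from the ring and no stereocentre is created. No ring is closed: two lactone rings are opened and four C–CH3 bonds are formed. The closest known reactions are the exhaustive methylation of coumarins to Z-configured diols (the classical entry to 2,2-dimethyl-2H-chromenes) and of dihydrocoumarins to phenolic tertiary alcohols, with CeCl3 used to enforce carbonyl addition. The step needs lactone-over-pyrone selectivity and 1,2- over 1,4-addition on the coumarin. The first is secured by the substrate: as the 7-phenoxide, and after the first opening also as the chelated 5-phenoxide, the pyrone is a vinylogous carboxylate and far less electrophilic than an aryl ester. The second is secured by the hard, oxophilic organocerium reagent, and the buffered NH4Cl quench should keep the Z-diol open.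

Step 12
Reactants: 18 2'-O-MOM seco-Kanzonol T
Product: 19 2'-O-MOM Kanzonol T
Conditions: PPTS (cat.), CH2Cl2, 4 Å molecular sieves, rt
Reagents that add atoms: none
Why: Acid-catalysed cyclodehydration: the doubly activated tertiary allylic alcohol ionises under PPTS (or loses water to an ortho-quinone methide) and the cis-disposed 4'-OH closes the 2,2-dimethyl-2H-pyran (six-membered O-cyclisation, equivalent to an oxa-6π closure); the 2'-oxygen is blocked as its MOM ether, and the saturated tertiary alcohol on ring A should not ionise under these conditions.

Step 13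
Reactants: 19 2'-O-MOM Kanzonol T
Product: 20 Kanzonol T
Conditions: 2 M aq. HCl, MeOH–THF, rt → 40 °C
Reagents that add atoms: none
Why: Acid-catalysed acetal cleavage of the aryl MOM ether under dilute, near-ambient conditions that the chromene and the non-allylic tertiary alcohol should tolerate.

## Compound list

1 | phloroglucinol (benzene-1,3,5-triol) | Oc1cc(O)cc(O)c1 | starting material
2 | acrylic acid | C=CC(=O)O | starting material
3 | 5,7-dihydroxychroman-2-one (5,7-dihydroxy-3,4-dihydrocoumarin) | O=C1CCc2c(O)cc(O)cc2O1 | intermediate
4 | 2,6-dihydroxybenzaldehyde | O=Cc1c(O)cccc1O | starting material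
5 | ethyl (E)-3-(2,6-dihydroxyphenyl)acrylate | CCOC(=O)/C=C/c1c(O)cccc1O | intermediate (not isolated)
6 | 5-hydroxycoumarin (5-hydroxy-2H-chromen-2-one) | O=c1ccc2c(O)cccc2o1 | intermediate
7 | 5-(allyloxy)coumarin | C=CCOc1cccc2oc(=O)ccc12 | intermediate
8 | 6-allyl-5-hydroxycoumarin | C=CCc1ccc2oc(=O)ccc2c1O | intermediate
9 | 6-allyl-5-methoxycoumarin | C=CCc1ccc2oc(=O)ccc2c1OC | intermediate
10 | 2-(5-methoxy-2-oxo-2H-chromen-6-yl)acetaldehyde | O=CCc1ccc2oc(=O)ccc2c1OC | intermediate (not isolated)
11 | 2-(5-methoxy-2-oxo-2H-chromen-6-yl)acetic acid | O=C(O)Cc1ccc2oc(=O)ccc2c1OC | intermediate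
12 | 5,7-dihydroxy-8-[2-(5-methoxy-2-oxo-2H-chromen-6-yl)acetyl]chroman-2-one | O=C1CCc2c(O)cc(O)c(C(=O)Cc3ccc4oc(=O)ccc4c3OC)c2O1 | intermediate
13 | 7-hydroxy-2'-methoxy isoflavone with a dihydrocoumarin lactone across C6 and 5-O and a coumarin lactone across C3' and 4'-O | O=C1CCc2c(O)cc3occ(-c4ccc5oc(=O)ccc5c4OC)c(=O)c3c2O1 | intermediate
14 | 7,2'-dihydroxy bis-lactone isoflavone (same two lactones as 13) | O=C1CCc2c(O)cc3occ(-c4ccc5oc(=O)ccc5c4O)c(=O)c3c2O1 | intermediate
15 | 7-O-acetyl-2'-hydroxy bis-lactone isoflavone | O=C1CCc2c(OC(C)=O)cc3occ(-c4ccc5oc(=O)ccc5c4O)c(=O)c3c2O1 | intermediate (not isolated)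
16 | 7-O-acetyl-2'-O-MOM bis-lactone isoflavone | O=C1CCc2c(OC(C)=O)cc3occ(-c4ccc5oc(=O)ccc5c4OCOC)c(=O)c3c2O1 | intermediate
17 | 7-hydroxy-2'-O-MOM bis-lactone isoflavone (present as its metal phenoxide) | O=C1CCc2c(O)cc3occ(-c4ccc5oc(=O)ccc5c4OCOC)c(=O)c3c2O1 | intermediate (not isolated)
18 | 2'-O-MOM seco-Kanzonol T: 5,7,4'-trihydroxy-6-(3-hydroxy-3-methylbutyl)-3'-[(Z)-3-hydroxy-3-methylbut-1-enyl]-2'-(methoxymethoxy)isoflavone | CC(C)(O)CCc1c(O)cc2occ(-c3ccc(O)c(/C=C\C(C)(C)O)c3OCOC)c(=O)c2c1O | intermediate
19 | 2'-O-MOM Kanzonol T | CC(C)(O)CCc1c(O)cc2occ(-c3ccc4c(c3OCOC)C=CC(C)(C)O4)c(=O)c2c1O | intermediate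
20 | Kanzonol T | CC(C)(O)CCc1c(O)cc2occ(-c3ccc4c(c3O)C=CC(C)(C)O4)c(=O)c2c1O | target

## Step count and least certain steps

Total: 13 steps. Longest linear sequence: 12 steps (from 4 through steps 2–13); step 1 is the one-step side branch that supplies 3.

**Step 11 (key step).** Most likely failures:
- stalling after a single methyl addition at one lactone, through enolisation of the intermediate methyl ketone or precipitation of the poly-metallated phenoxides from THF at low temperature;
- conjugate addition at C4 of the coumarin;
- attack on the pyrone before the acetate has been cleaved.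

Fallback, from 16 back to 18: the aluminium amide from Me3Al and N,O-dimethylhydroxylamine hydrochloride should open the more reactive saturated aryl lactone and remove the acetate, giving the ring A Weinreb amide F1 with the coumarin intact (an opened coumarin amide would reclose on work-up). MeMgBr should then convert the amide into a methyl ketone without over-addition, because the chelated tetrahedral intermediate persists until work-up, and at the same time add twice to the coumarin, giving ketone diol F2. A separate MeMgBr/CeCl3 addition to the isolated ketone should then give 18. The enolisable ketone is thus handled in a dedicated step.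

**Step 7.** Most likely failures:
- competing acylation at C6, the position between the two hydroxyls;
- double acylation;
- Lewis-acid opening and re-closure of the lactone onto the other ortho oxygen.

Each would erode the regiochemical information on which ring C closure depends.

Fallback, from 1 and 11 back to 14, with ring C built first on the symmetric triphenol and the chain placed on C6 by a Claisen rearrangement that has no positional choice:
- BF3·OEt2 acylation of 1 with 11 gives the symmetric deoxybenzoin F3.
- DMF/MsCl/BF3·OEt2 closure gives the 5,7-dihydroxyisoflavone F4.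
- One equivalent of MeI/K2CO3 methylates only the non-chelated 7-OH, giving 7-methyl ether F5.
- Allyl bromide/K2CO3 in warm DMF gives the 5-O-allyl ether F6.
- Heating in PhNEt2 moves the allyl group to the only free ortho carbon, C6, giving the 6-allyl-5-hydroxy compound F7.
- 9-BBN followed by NaBO3 gives the primary alcohol F8.
- TEMPO/PhI(OAc)2 gives the propanoic acid F9.
- Carbodiimide lactonisation onto the 5-OH gives the 7-methoxy bis-lactone F10.
- BBr3 cleaves both methyl ethers and returns the route to 14.

**Step 10.** Most likely failures: incomplete discrimination between the two phenols in the acylation (some 2'-acetate or diacetate), sluggish alkylation of the hindered 2'-OH, or acetyl transfer under the basic conditions. Any of these would put the MOM group on the wrong oxygen.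

Fallback, from 14 to 20, with no site selection: both phenols are converted with excess MOMCl/i-Pr2NEt into the 7,2'-bis-MOM bis-lactone F11. MeLi/CeCl3 gives the bis-MOM seco-diol F12; here the pyrone is shielded by the chelated 5-phenoxide released when the ring A lactone opens. PPTS gives 7,2'-bis-O-MOM Kanzonol T F13, and dilute HCl in MeOH removes both acetals to give 20.

**Step 13.** Most likely failures: acid-induced cyclisation of the side-chain tertiary alcohol onto the 5- or 7-hydroxyl (chroman formation), solvolysis of that alcohol to its methyl ether, or slow acetal cleavage that tempts harsher acid.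

Fallback, from 14 to 20, ending with fluoride in place of acid: 14 is acetylated selectively as in step 10 and 15 is isolated. TBSOTf/2,6-lutidine gives the 7-O-acetyl-2'-O-TBS bis-lactone F14. MeLi/CeCl3 gives the 2'-O-TBS seco-diol F15, PPTS gives 2'-O-TBS Kanzonol T F16, and buffered TBAF gives 20.

**Step 1.** Most likely failures: O-acylation followed by Fries-type C-acylation leading to the chroman-4-one series, a second annulation on the still activated ring, or polymerisation of 2.

Fallback, from 1 back to 3: Pechmann condensation of 1 with ethyl propiolate and ZnCl2 gives 5,7-dihydroxycoumarin F17, and hydrogenation of its lactone C=C bond (H2, Pd/C) gives 3.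

## Further compounds

F1 | step 11 | ring A Weinreb amide: 5,7-dihydroxy-6-[3-(N-methoxy-N-methylamino)-3-oxopropyl]-2'-O-MOM isoflavone with the 3',4'-coumarin lactone intact | CON(C)C(=O)CCc1c(O)cc2occ(-c3ccc4oc(=O)ccc4c3OCOC)c(=O)c2c1O
F2 | step 11 | ketone diol: 5,7,4'-trihydroxy-6-(3-oxobutyl)-3'-[(Z)-3-hydroxy-3-methylbut-1-enyl]-2'-(methoxymethoxy)isoflavone | CC(=O)CCc1c(O)cc2occ(-c3ccc(O)c(/C=C\C(C)(C)O)c3OCOC)c(=O)c2c1O
F3 | step 7 | 2-(5-methoxy-2-oxo-2H-chromen-6-yl)-1-(2,4,6-trihydroxyphenyl)ethanone | O=C(Cc1ccc2oc(=O)ccc2c1OC)c1c(O)cc(O)cc1O
F4 | step 7 | 5,7-dihydroxy-3-(5-methoxy-2-oxo-2H-chromen-6-yl)-4H-chromen-4-one | O=c1c(-c2ccc3oc(=O)ccc3c2OC)coc2cc(O)cc(O)c12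
F5 | step 7 | 5-hydroxy-7-methoxy-3-(5-methoxy-2-oxo-2H-chromen-6-yl)-4H-chromen-4-one | O=c1c(-c2ccc3oc(=O)ccc3c2OC)coc2cc(OC)cc(O)c12
F6 | step 7 | 5-(allyloxy)-7-methoxy-3-(5-methoxy-2-oxo-2H-chromen-6-yl)-4H-chromen-4-one | C=CCOc1cc(OC)cc2occ(-c3ccc4oc(=O)ccc4c3OC)c(=O)c12
F7 | step 7 | 6-allyl-5-hydroxy-7-methoxy-3-(5-methoxy-2-oxo-2H-chromen-6-yl)-4H-chromen-4-one | C=CCc1c(OC)cc2occ(-c3ccc4oc(=O)ccc4c3OC)c(=O)c2c1O
F8 | step 7 | 5-hydroxy-6-(3-hydroxypropyl)-7-methoxy-3-(5-methoxy-2-oxo-2H-chromen-6-yl)-4H-chromen-4-one | OCCCc1c(OC)cc2occ(-c3ccc4oc(=O)ccc4c3OC)c(=O)c2c1O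
F9 | step 7 | 3-[5-hydroxy-7-methoxy-3-(5-methoxy-2-oxo-2H-chromen-6-yl)-4-oxo-4H-chromen-6-yl]propanoic acid | OC(=O)CCc1c(OC)cc2occ(-c3ccc4oc(=O)ccc4c3OC)c(=O)c2c1O
F10 | step 7 | 7,2'-dimethoxy bis-lactone isoflavone (7-O-methyl ether of 13) | O=C1CCc2c(OC)cc3occ(-c4ccc5oc(=O)ccc5c4OC)c(=O)c3c2O1
F11 | step 10 | 7,2'-bis-O-MOM bis-lactone isoflavone | O=C1CCc2c(OCOC)cc3occ(-c4ccc5oc(=O)ccc5c4OCOC)c(=O)c3c2O1
F12 | step 10 | 7,2'-bis-O-MOM seco-Kanzonol T (Z-alkene, free 5-OH and 4'-OH) | CC(C)(O)CCc1c(OCOC)cc2occ(-c3ccc(O)c(/C=C\C(C)(C)O)c3OCOC)c(=O)c2c1O
F13 | step 10 | 7,2'-bis-O-MOM Kanzonol T | CC(C)(O)CCc1c(OCOC)cc2occ(-c3ccc4c(c3OCOC)C=CC(C)(C)O4)c(=O)c2c1O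
F14 | step 13 | 7-O-acetyl-2'-O-(tert-butyldimethylsilyl) bis-lactone isoflavone | O=C1CCc2c(OC(C)=O)cc3occ(-c4ccc5oc(=O)ccc5c4O[Si](C)(C)C(C)(C)C)c(=O)c3c2O1
F15 | step 13 | 2'-O-(tert-butyldimethylsilyl) seco-Kanzonol T (Z-alkene) | CC(C)(O)CCc1c(O)cc2occ(-c3ccc(O)c(/C=C\C(C)(C)O)c3O[Si](C)(C)C(C)(C)C)c(=O)c2c1O
F16 | step 13 | 2'-O-(tert-butyldimethylsilyl) Kanzonol T | CC(C)(O)CCc1c(O)cc2occ(-c3ccc4c(c3O[Si](C)(C)C(C)(C)C)C=CC(C)(C)O4)c(=O)c2c1O
F17 | step 1 | 5,7-dihydroxycoumarin | O=c1ccc2c(O)cc(O)cc2o1
A1 | alternative 1 | 2,2-dimethyl-2H-chromen-5-yl 3-bromo-6-(3-hydroxy-3-methylbutyl)-5,7-bis(methoxymethoxy)-4-oxo-4H-chromene-2-carboxylate | CC(C)(O)CCc1c(OCOC)cc2oc(C(=O)Oc3cccc4OC(C)(C)C=Cc34)c(Br)c(=O)c2c1OCOC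
A2 | alternative 1 | lactone-bridged 5,7-bis-O-MOM isoflavone (ester oxygen on C2', carboxyl carbon on C2) | CC(C)(O)CCc1c(OCOC)cc2oc3c(c(=O)c2c1OCOC)-c1ccc2OC(C)(C)C=Cc2c1OC3=O
A3 | alternative 2 | 2,2-dimethyl-2H,5H-pyrano[4,3-b]pyran-5-one | CC1(C)C=CC2=C(O1)C=COC2=O
A4 | alternative 2 | 5,7-bis(methoxymethoxy)-6-[3-methyl-3-(triethylsilyloxy)butyl]-3-{[2-(trimethylsilyl)ethoxy]ethynyl}-4H-chromen-4-one | CC(C)(O[Si](CC)(CC)CC)CCc1c(OCOC)cc2occ(C#COCC[Si](C)(C)C)c(=O)c2c1OCOC
A5 | alternative 2 | 5,7-bis-O-MOM, 2'-O-[2-(trimethylsilyl)ethyl], chain-O-triethylsilyl Kanzonol T | CC(C)(O[Si](CC)(CC)CC)CCc1c(OCOC)cc2occ(-c3ccc4OC(C)(C)C=Cc4c3OCC[Si](C)(C)C)c(=O)c2c1OCOC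
A6 | alternative 3 | 3,5-bis(methoxymethoxy)-4-[3-methyl-3-(triethylsilyloxy)butyl]-2-(trimethylsilyl)phenyl trifluoromethanesulfonate | CC(C)(O[Si](CC)(CC)CC)CCc1c(OCOC)cc(OS(=O)(=O)C(F)(F)F)c([Si](C)(C)C)c1OCOC
A7 | alternative 3 | 3,5-bis(methoxymethoxy)-4-[3-methyl-3-(triethylsilyloxy)butyl]benzyne (aryne across the future C4a and C8a) | CC(C)(O[Si](CC)(CC)CC)CCC1=C(OCOC)C#CC=C1OCOC
A8 | alternative 3 | methyl 2-[5-(methoxymethoxy)-2,2-dimethyl-2H-chromen-6-yl]-3-oxopropanoate | COC(=O)C(C=O)c1ccc2OC(C)(C)C=Cc2c1OCOC
A9 | alternative 3 | 5,7,2'-tris-O-MOM, chain-O-triethylsilyl Kanzonol T | CC(C)(O[Si](CC)(CC)CC)CCc1c(OCOC)cc2occ(-c3ccc4OC(C)(C)C=Cc4c3OCOC)c(=O)c2c1OCOC
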